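**Retrosynthetic overview**
1. The pyranone O1–C2 bond is the key C–O bond and is closed last by cyclodehydration. Opening it gives a 2-methoxy-1,3-diketone, which divides into phloroglucinol (ring A) and an α-methoxy aroylketene, that is, an α-methoxy β-keto ester.
2. The 5'-prenyl C–C bond is not made directly. A retro-[3,3] shift traces it to a 4'-O-(1,1-dimethylallyl) ether, a second strategic C–O bond that also masks the 4'-OH until the last step.
3. The β-keto ester comes from a crossed Claisen condensation of methyl methoxyacetate (C3, C4, 3-OMe) with O-tert-prenylated methyl vanillate (ring B, C2).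
4. The aryl tert-allyl ether comes from Pd-catalysed O-allylation of methyl vanillate with the tert-butyl carbonate of 2-methylbut-3-en-2-ol.
5. Ring order: rings A and B are bought. Ring C is the only ring formed, in the final step.

Assumption: the target has no stereocentre and no stereogenic double bond, so it is achiral and needs no enantiocontrol. The one stereocentre met on the way (C2 of 8, 10 and 12) is racemic and labile, and it is erased when ring C aromatises.

**Step 1**
Reactants: 1 2-methylbut-3-en-2-ol
Product: 3 tert-butyl 2-methylbut-3-en-2-yl carbonate, via lithium 2-methylbut-3-en-2-olate 2 (not isolated)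
Conditions: n-BuLi (1.05 equiv), THF, 0 °C, 30 min; Boc2O (1.1 equiv), 0 °C to rt, 3 h; H2O quench
Reagents that add atoms: di-tert-butyl dicarbonate, CC(C)(C)OC(=O)OC(=O)OC(C)(C)C; n-butyllithium, [Li]CCCC (supplies only the lithium of 2)
Why: Alkoxide acylation (mixed carbonate formation), in which the hindered tertiary alcohol reacts cleanly as its lithium alkoxide and takes one tert-butoxycarbonyl group from Boc2O; no stereocentre is formed.

**Step 2**
Reactants: 3 tert-butyl 2-methylbut-3-en-2-yl carbonate; 4 methyl vanillate (methyl 4-hydroxy-3-methoxybenzoate)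
Product: 5 methyl 3-methoxy-4-[(2-methylbut-3-en-2-yl)oxy]benzoate
Conditions: 3 (1.5 equiv), Pd(PPh3)4 (3 mol %), THF, 0 °C, 2–4 h, stopped as soon as 4 is consumed
Reagents that add atoms: none
Why: Tsuji–Trost O-allylation, in which zerovalent palladium ionises 3 with loss of CO2 and tert-butoxide (which deprotonates 4) and the phenoxide attacks the more substituted, more cationic terminus of the 1,1-dimethyl-π-allyl complex under kinetic control at 0 °C to form the aryl–O–C(CH3)2 bond; no stereocentre is formed.

**Step 3**
Reactants: 5 methyl 3-methoxy-4-[(2-methylbut-3-en-2-yl)oxy]benzoate; 6 methyl methoxyacetate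
Product: 8 methyl 2-methoxy-3-{3-methoxy-4-[(2-methylbut-3-en-2-yl)oxy]phenyl}-3-oxopropanoate (racemic), via lithium enolate of methyl methoxyacetate 7 (not isolated)
Conditions: 6 (2.5 equiv), LDA (commercial solution, 2.4 equiv), THF, −78 °C, 45 min; add 5, −78 to −10 °C, 3 h; AcOH quench at −78 °C
Reagents that add atoms: lithium diisopropylamide, [Li+].CC(C)[N-]C(C)C (supplies only the lithium of 7)
Why: Crossed Claisen condensation, in which preformed enolate 7 has almost no neutral ester left for self-condensation, 5 cannot enolise, and deprotonation of the β-keto ester product drives the addition–elimination; the new C2 stereocentre is racemic and labile and disappears in step 4.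

**Step 4**
Reactants: 8 methyl 2-methoxy-3-{3-methoxy-4-[(2-methylbut-3-en-2-yl)oxy]phenyl}-3-oxopropanoate; 9 phloroglucinol (benzene-1,3,5-triol, anhydrous)
Product: 13 dodoviscin J (5,7-dihydroxy-2-[4-hydroxy-3-methoxy-5-(3-methylbut-2-en-1-yl)phenyl]-3-methoxy-4H-chromen-4-one), via C-prenyl keto ester 10 (not isolated), via methoxy aroylketene 11 (not isolated), via 2-methoxy-1,3-diketone 12 (not isolated)
Conditions: 8, Ph2O (1 M), Ar, 175 °C, 1 h; then 9 (1.5 equiv), 240 °C, Ar sweep through a short-path head (MeOH and H2O distil off), 25 min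
Reagents that add atoms: none
Why: Proposed new method: a one-flask aromatic Claisen rearrangement/acylketene annulation without any protecting group, in which at 175 °C the tertiary allyl group moves through a chair [3,3] transition state from O4' to C5' (the only ortho carbon bearing hydrogen) with allyl inversion, giving the linear prenyl group and the free phenol of 10; at 240 °C the enol of 10 expels methanol to give α-methoxy aroylketene 11, whose O-acylation of any phenol present is reversible at this temperature whereas C-acylation of threefold-symmetric 9 gives the hydrogen-bond-locked diketone 12 irreversibly; an ortho hydroxyl of 12 then adds to the aroyl carbonyl and loss of water forms the O1–C2 bond and the aromatic γ-pyrone, while the absence of any acid stronger than a phenol keeps coumarin (Pechmann-type) formation and chroman closure of the o-prenylphenol slow; the closest known reaction types are the Mentzer (Simonis-type) pyrocondensation of phenols with simple β-keto esters and the thermal aromatic Claisen rearrangement, and the new element is their merger on an α-alkoxy β-keto ester carrying a tert-allyl aryl ether; no stereocentre is formed.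

**Compound list**
1 | 2-methylbut-3-en-2-ol | CC(C)(O)C=C | starting material
2 | lithium 2-methylbut-3-en-2-olate | [Li+].[O-]C(C)(C)C=C | intermediate (not isolated)
3 | tert-butyl 2-methylbut-3-en-2-yl carbonate | CC(C)(C)OC(=O)OC(C)(C)C=C | intermediate
4 | methyl vanillate (methyl 4-hydroxy-3-methoxybenzoate) | COC(=O)c1ccc(O)c(OC)c1 | starting material
5 | methyl 3-methoxy-4-[(2-methylbut-3-en-2-yl)oxy]benzoate | COC(=O)c1ccc(OC(C)(C)C=C)c(OC)c1 | intermediate
6 | methyl methoxyacetate | COCC(=O)OC | starting material
7 | lithium enolate of methyl methoxyacetate (geometry of no consequence) | [Li+].[O-]C(OC)=COC | intermediate (not isolated)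
8 | methyl 2-methoxy-3-{3-methoxy-4-[(2-methylbut-3-en-2-yl)oxy]phenyl}-3-oxopropanoate (racemic, labile C2) | COC(=O)C(OC)C(=O)c1ccc(OC(C)(C)C=C)c(OC)c1 | intermediate
9 | phloroglucinol (benzene-1,3,5-triol) | Oc1cc(O)cc(O)c1 | starting material
10 | methyl 3-[4-hydroxy-3-methoxy-5-(3-methylbut-2-en-1-yl)phenyl]-2-methoxy-3-oxopropanoate (racemic) | COC(=O)C(OC)C(=O)c1cc(OC)c(O)c(CC=C(C)C)c1 | intermediate (not isolated)
11 | 3-[4-hydroxy-3-methoxy-5-(3-methylbut-2-en-1-yl)phenyl]-2-methoxy-3-oxoprop-1-en-1-one (α-methoxy aroylketene) | COC(=C=O)C(=O)c1cc(OC)c(O)c(CC=C(C)C)c1 | intermediate (not isolated)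
12 | 1-[4-hydroxy-3-methoxy-5-(3-methylbut-2-en-1-yl)phenyl]-2-methoxy-3-(2,4,6-trihydroxyphenyl)propane-1,3-dione (racemic) | COC(C(=O)c1cc(OC)c(O)c(CC=C(C)C)c1)C(=O)c1c(O)cc(O)cc1O | intermediate (not isolated)
13 | dodoviscin J (achiral) | COc1cc(-c2oc3cc(O)cc(O)c3c(=O)c2OC)cc(CC=C(C)C)c1O | target

**Totals**
Total step count: 4. Longest linear sequence: 4 steps (1 → 3 → 5 → 8 → 13).

**Three steps most likely to fail**

*Step 4 (proposed new step).*
- Risks: loss of isoprene from the tert-allyl ether before it rearranges, chroman closure of the o-prenylphenol at 240 °C, decarboxylative cleavage of the keto ester by the water released, and competing coumarin formation.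
- Fallback (known chemistry only, no prenyl-bearing compound above 190 °C): it sets out from 9 and 5 and comes back to the route at 13. Hoesch acylation of 9 with methoxyacetonitrile (ZnCl2, HCl gas, Et2O, 0 °C; then H2O, reflux) gives 2-methoxy-1-(2,4,6-trihydroxyphenyl)ethan-1-one F1. In parallel, 5 is saponified (LiOH, THF/H2O, rt; AcOH to pH 5) to 3-methoxy-4-[(2-methylbut-3-en-2-yl)oxy]benzoic acid F2. DCC (0.5 equiv, CH2Cl2, 0 °C) dehydrates this acid to 3-methoxy-4-[(2-methylbut-3-en-2-yl)oxy]benzoic anhydride F3. Allan–Robinson condensation of F1 with F3 (4 equiv, Et3N, 150 °C; then KOH, aqueous MeOH, reflux, to cleave O-aroyl groups) gives 5,7-dihydroxy-3-methoxy-2-{3-methoxy-4-[(2-methylbut-3-en-2-yl)oxy]phenyl}-4H-chromen-4-one F4. Any portion that has already rearranged emerges from the hydrolysis as 13. A separate aromatic Claisen rearrangement (N,N-diethylaniline, 190 °C) converts F4 into 13.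

*Step 3.*
- Risks: the electron-rich benzoate 5 is a slow acceptor, and enolate 7 decays by self-condensation on warming.
- Fallback (aldol/oxidation instead of ester acylation): it sets out from 3 and comes back to the route at 8. Commercial vanillin takes the place of 4 in the step 2 protocol (3, Pd(PPh3)4, THF, 0 °C) and gives 3-methoxy-4-[(2-methylbut-3-en-2-yl)oxy]benzaldehyde F5. Aldol addition of enolate 7 (6, LDA, THF, −78 °C; AcOH quench) to this far more electrophilic aldehyde gives methyl 3-hydroxy-2-methoxy-3-{3-methoxy-4-[(2-methylbut-3-en-2-yl)oxy]phenyl}propanoate F6 as a racemic syn/anti mixture. Dess–Martin periodinane (NaHCO3, CH2Cl2, rt) oxidises it to 8.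

*Step 2.*
- Risks: the fairly acidic phenoxide of 4 is a good leaving group, so the palladium catalyst can re-ionise 5 and erode it to the linear O-prenyl ether.
- Fallback (propargyl route with no π-allyl intermediate, which also makes step 1 unnecessary): it sets out from 4 and comes back to the route at 5. Alkylation of 4 with 3-chloro-3-methylbut-1-yne (CuCl2 1 mol %, DBU, MeCN, 0 °C) gives methyl 3-methoxy-4-[(2-methylbut-3-yn-2-yl)oxy]benzoate F7. Semihydrogenation (H2 1 atm, Pd on CaCO3 poisoned with Pb(OAc)2, quinoline, EtOAc, rt) gives 5.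

**Further compounds**
F1 | step 4 | 2-methoxy-1-(2,4,6-trihydroxyphenyl)ethan-1-one | COCC(=O)c1c(O)cc(O)cc1O
F2 | step 4 | 3-methoxy-4-[(2-methylbut-3-en-2-yl)oxy]benzoic acid | OC(=O)c1ccc(OC(C)(C)C=C)c(OC)c1
F3 | step 4 | 3-methoxy-4-[(2-methylbut-3-en-2-yl)oxy]benzoic anhydride | C=CC(C)(C)Oc1ccc(cc1OC)C(=O)OC(=O)c1ccc(OC(C)(C)C=C)c(OC)c1
F4 | step 4 | 5,7-dihydroxy-3-methoxy-2-{3-methoxy-4-[(2-methylbut-3-en-2-yl)oxy]phenyl}-4H-chromen-4-one | COc1cc(ccc1OC(C)(C)C=C)-c1oc2cc(O)cc(O)c2c(=O)c1OC
F5 | step 3 | 3-methoxy-4-[(2-methylbut-3-en-2-yl)oxy]benzaldehyde | O=Cc1ccc(OC(C)(C)C=C)c(OC)c1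
F6 | step 3 | methyl 3-hydroxy-2-methoxy-3-{3-methoxy-4-[(2-methylbut-3-en-2-yl)oxy]phenyl}propanoate (racemic syn/anti mixture) | COC(=O)C(OC)C(O)c1ccc(OC(C)(C)C=C)c(OC)c1
F7 | step 2 | methyl 3-methoxy-4-[(2-methylbut-3-yn-2-yl)oxy]benzoate | COC(=O)c1ccc(OC(C)(C)C#C)c(OC)c1
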